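The temperature stays fixed, so time and vessel are what differ between the 4 set-ups, and the charge is the same in each.

| flask | substrate | partner | free catalyst | impurity | remark | time |
|---|---|---|---|---|---|---|
| north-east | 0.0010 M | 1.50 mM | 2.0 µM | 2.2 µM | one stirred flow tank at steady state, fed with the mixture as stated, mean residence time 40 s |  |
| south-west | 0.0010 M | 1.50 mM | 2.0 µM | 2.2 µM | a single well-mixed tank run continuously and read at steady state, 200 s in it on average |  |
| east | 0.0010 M (fed, over 40.0 s) | 1.50 mM | 2.0 µM | 2.2 µM | a stirred flask in which substrate is dosed at a steady rate over 40.0 s without added volume, worked up at 40 s | 40 s |
| south | 0.0010 M | 1.50 mM | 2.0 µM | 2.2 µM | everything together in a closed stirred flask, run for 40 s | 40 s |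

    catalyst intermediate C → free catalyst + target (k1 = 137 s⁻¹)
    free catalyst + impurity → spent catalyst (k2 = 1.65 × 10⁶ M⁻¹ s⁻¹)
    catalyst intermediate B ⇌ released group + catalyst intermediate C (K3 = 0.00204 M, k3 = 554 s⁻¹)
    substrate + free catalyst → catalyst intermediate A (k4 = 7.15 × 10⁵ M⁻¹ s⁻¹)
    partner + catalyst intermediate A ⇌ catalyst intermediate B (K5 = 1800 M⁻¹, k5 = 43400 M⁻¹ s⁻¹)
    partner → decomposition product (k6 = 6.62 × 10⁻⁵ s⁻¹)

- the stated concentrations are those of everything mixed, before any reaction; amounts are the same in each set-up
- the feed brings no volume worth counting
- run time (east): 40 s

1. order of the set-ups by the amount of target at the outlet or at the end, in percent of the substrate put in, highest first (north-east / south-west / east / south)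
2. amount of target at the outlet or at the end, in percent of the substrate put in, north-east
3. amount of target at the outlet or at the end, in percent of the substrate put in, south-west
4. amount of target at the outlet or at the end, in percent of the substrate put in, east
5. amount of target at the outlet or at the end, in percent of the substrate put in, south

Free catalyst is charged in the smaller amount against impurity, 2.0 µM against 2.2 µM, so it is the limiting reagent of the poisoning, and I write its balance: free catalyst, the 3 intermediates and spent catalyst together hold the charge.

I take the closed flask south first, at its charge, and climb from fast to slow. Free catalyst takes up substrate in 1.40 ms, catalyst intermediate B breaks in 1.81 ms, catalyst intermediate C gives target in 7.30 ms, and catalyst intermediate A meets partner in 15.4 ms. That last wait is longer than the others, so catalyst intermediate A is the resting state at the start, and one turn of the forward steps lasts about 25.9 ms.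

On the next rung, free catalyst meets substrate at 715 s⁻¹ and impurity at 3.63 s⁻¹, so it makes about 197 turns per loss. That gives a first catalyst life of 5.09 s, shorter than the 40 s run. Partner decomposes far more slowly, with a half-life of 175 min.

Both losses draw on free catalyst, so its concentration cancels from their ratio. What remains is the selectivity factor, the constant of substrate uptake over the constant of poisoning, 0.433. In a closed flask, the fraction of substrate left equals the fraction of impurity left raised to this power. When the catalyst charge has been used up, 0.200 µM of impurity remains, so south has a ceiling of 64.6%, counting substrate lost as target. In the dosed flask east, substrate starts from nothing and the turns per loss at first grow by 4.92 s⁻¹, with impurity taken at its charge, so I put east last without a figure. My hand stops there.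

The forecast gives south-west > south > north-east > east, with 49% for north-east, 68% for south-west, 6% for east and 57% for south. Its ground is that “high substrate protects the catalyst”.

The simulation gives south-west > south > north-east > east, with 49.4% for north-east, 68.6% for south-west, 6.37% for east and 56.8% for south.

South reads under its ceiling of 64.6%, while the south-west tank reads above it. The tank works at its outlet concentrations, so the power becomes a plain ratio: substrate lost over substrate left equals 0.433 times impurity lost over impurity left. With 31.4% of the substrate left in south-west, 1.84 µM of impurity is lost, less than the 2.0 µM of catalyst charged. Poisoning is one part of the gap between the flasks east and south-west: with that step struck out, the target of east minus the target of south-west goes from −62 percentage points to −4.7 points.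

(Its constants were chosen freely.)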